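## Structural features

The target is a cyclopentane (ring carbons C8, C9, C10, C11, C12; prostanoic acid numbering) with two chains on neighbouring ring carbons. C8 carries a saturated seven-carbon carboxylic acid chain (C1–C7). C12 carries an eight-carbon chain (C13–C20) with an E C13=C14 double bond and an allylic carbinol at C15. Four ring carbons are stereogenic: at C8/C9 the C7 chain and the hydroxyl lie on the same face, at C11/C12 the hydroxyl and the C13 chain lie on opposite faces, and the chains on C8 and C12 are trans, so the two ring hydroxyls are cis-1,3 across the C10 methylene. The fifth stereocentre, C15 (S), is insulated from the ring by the double bond and needs its own control element. The triol acid itself is fairly robust, apart from the acid-sensitive C15 allylic alcohol. The fragile functions on the way are a β-silyloxy aldehyde (prone to β-elimination), a γ-enolisable enone and a methyl ester. The real difficulty is the cis-C8/C9, trans-C8/C12, trans-C11/C12 pattern in the presence of two long functionalised chains. The key step exploits the fact that C12 is the γ-carbon of a C13=C14–C15 enone in a 15-oxo precursor while C11 is a carbinol carbon, so an open chain with C8 and C9 already set and the enone already in place can close the ring by forming C11–C12.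

## Logic of the disconnections

**23 to 21 (through 22).** Only heteroatom bonds are restored: the O–CH3 bond of an ester at C1 and the O–Si bond at C9. The acid and the C9 hydroxyl must be masked while base, oxidants and a borane are used. The gain is that one ester and one silyl ether are the only spectator groups in the route. The forward step must cleave both without dehydrating or epimerising the triol.

**21 to 20.** The C15–H bond is cut, turning the carbinol into a ketone. This removes the isolated stereocentre and creates the enone that makes C12 acidic. The forward step must deliver hydride to one face of an acyclic enone under reagent control, without conjugate reduction and in the presence of a free C11 hydroxyl.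

**20 to 19.** The C11–C12 ring bond is cut. This opens the cyclopentane and removes two stereocentres (C11, C12), leaving an acyclic chain whose only stereocentres are the adjacent C8 and C9. The forward step must deprotonate at C12 and not at C16, add through the γ-carbon, and control C11 and C12 relative to C8/C9. It must also outrun enolisation of the aldehyde towards C10. For that reason 19 keeps a bulky, non-chelating, poor leaving group on O9 and a simple methyl ester; an acyl group on O9 would be eliminated and a free hydroxyl would add to C13.

**19 to 17 (through 18).** The C11 aldehyde is traced to a benzyl-type ether of the primary alcohol. The aldehyde cannot survive the earlier organometallic and metathesis steps. The demand is orthogonality: the C11 ether must fall under neutral oxidative conditions that leave the C9 silyl ether, the enone and the ester intact, and the oxidation must be non-basic.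

**17 to 15 and 16.** The C13=C14 double bond is cut. Seven carbons (C14–C20) are removed as a commercial vinyl ketone, and 15 keeps only a terminal alkene. The forward step must be cross-selective and E-selective, with loss of the two terminal CH2 groups as a volatile alkene.

**15 to 12 and 13 (through 14).** The C6–C7 bond is cut. Six carbons including the ester are removed as a commercial bromo ester, used as its organozinc. The forward step is an sp3–sp3 coupling at a β-branched primary carbon; it must avoid β-hydride elimination and tolerate ester, alkene and ethers.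

**12 to 10 (through 11).** The C7–I bond is traced to C7–OH and then to the C7 acyl–nitrogen bond of the auxiliary. C7 is thus the carbonyl carbon of the aldol donor. The forward steps must cleave the auxiliary reductively without retro-aldol (hence O9 is silylated first) and substitute at C7 without touching C8.

**10 to 4 and 7 (through 9 and 8).** After removal of the O–Si bond the C8–C9 bond is cut. Both remaining stereocentres are then made in one step from an achiral aldehyde and an imide that carries the future C12–C14 as an allyl group. The forward step must be syn-selective, with absolute control by the auxiliary from 2.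

**4 to 1 and 2 (through 3); 7 to 5 (through 6).** An N–acyl bond and a benzylic C–O bond are cut, reaching commercial materials. The only demands are mono-protection of a symmetrical diol and oxidation to a β-alkoxy aldehyde without elimination.

## Other disconnections considered

**Alternative 1:** The cut removes both chains and then opens the ring at C8–C9 and C11=C12, so that all ring carbons come from two molecules of succinaldehyde A1. In the forward key step (S)-proline joins two molecules of A1 by an enamine aldol (C8–C9), an ammonium salt promotes the intramolecular aldol condensation (C11=C12), and O9 closes onto C6, giving the bicyclic enal lactol A2. From A2 the ω-chain would enter by conjugate addition of a vinyl copper reagent that already carries the 15S centre, the C11 oxygen by cleavage of the trapped enol ether and reduction, and the α-chain by Wittig reaction at the lactol.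
- In its favour: ring, C8 and C9 arise in one catalytic operation from an achiral C4 unit, and C15 arrives preformed.
- Against it here: A1 oligomerises readily, so the key step must compete with polymer formation. The Wittig step leaves a C5=C6 double bond that the saturated chain of 23 does not have, so a hydrogenation selective against C13=C14 would be needed.
- Comparison: on step economy and on control of C15 this alternative is the better plan. On enantiocontrol of C8/C9 it is at least equal (catalyst instead of auxiliary). Mechanistically both rest on aldol chemistry, but here the enamine has no competing acidic site, which is an advantage over the chosen plan. The chosen plan is better on structure: it installs the saturated α-chain directly, with no alkene discrimination, and has the ω-chain in place at ring closure.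

**Alternative 2:** The cut is biomimetic: C8–C12 and the C–O bonds at C9, C11 and C15 are removed together, leading to dihomo-γ-linolenic acid A3. In the forward step cyclooxygenase abstracts the C13 hydrogen; O2 is trapped at C11; the peroxyl radical closes onto C9; C8–C12 forms; and a second O2 is taken up at C15, giving the endoperoxide hydroperoxide PGG1 A4. Reduction of both O–O bonds of A4 would give 23 directly.
- In its favour: every stereocentre, the ring and the E alkene are set in one step, and the route has two operations.
- Against it here: the enzyme inactivates itself during turnover and must be supplied in quantity. A4 is a labile peroxide that can rearrange to ketols before it is reduced. A3 is itself a costly polyunsaturated acid, not a simple building block. The method gives no access to analogues.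
- Comparison: on step economy and on stereocontrol this alternative is clearly the better. Structurally it forms C8–C12 by a radical cascade where the chosen plan forms C11–C12 by ionic aldol chemistry. The chosen plan is better in scalability with ordinary reagents, in handling of intermediates and in flexibility.

**Alternative 3:** The cut is C10–C11, leading to the acyclic α-diazo β-keto ester A5, in which C12 bears two identical benzyloxymethyl arms. In the forward step Rh2(OAc)4 generates the C10 carbenoid, which inserts into an ether-activated C–H bond of one arm in a 1,5 sense, giving the cyclopentanone A6 with C11 and C12 set relative to C8.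
- In its favour: the ring closure is neutral, so there is no carbanion chemistry and no enolisable aldehyde; one C–C bond formation sets two stereocentres; and the ether oxygen activates the reacting C–H bond.
- Against it here: C8 must be set beforehand next to a ketone, where it can epimerise. The carbenoid must choose between two diastereotopic arms, and the C6–H bond of the α-chain is an equally placed 1,5 competitor. After ring closure a long sequence remains: removal of the allyl ester carbon, reduction of the C9 ketone to the α-alcohol, debenzylation, selective oxidation at C13, olefination and C15 reduction.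
- Comparison: mechanistically this ring closure is more secure than the chosen one, because no second acidic site competes; on that point the alternative is the better. On kinetic control of C11/C12 it is equal or better. The chosen plan is better in step economy after ring closure (two operations against roughly seven), avoids a diazo compound, and sets C9 by aldol instead of by late ketone reduction.

Key step: step 12

Remark: prostanoic acid numbering is used for all intermediates. The terminal alkene carbon of 15 is lost in step 9, and C14 of 17 comes from 16. (R)-4-Benzyloxazolidin-2-one is taken as a commercial auxiliary.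

## Route

Step 1
Reactants: 1 pent-4-enoic acid; 2 (R)-4-benzyloxazolidin-2-one
Product: 4 (R)-4-benzyl-3-(pent-4-enoyl)oxazolidin-2-one, via pent-4-enoic pivalic anhydride 3 (not isolated)
Conditions: PivCl, Et3N, THF, −20 °C; then LiCl, 2, −20 °C to rt
Reagents that add atoms: pivaloyl chloride, CC(C)(C)C(=O)Cl (its acyl group is carried only by 3)
Why: Mixed-anhydride N-acylation of an oxazolidinone; the hindered pivaloyl carbonyl directs attack of the lithium-activated auxiliary to the pentenoyl carbonyl, and no stereocentre is touched.

Step 2
Reactants: 5 propane-1,3-diol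
Product: 6 3-[(4-methoxybenzyl)oxy]propan-1-ol
Conditions: 5 (3 equiv), NaH (1 equiv), THF, 0 °C; then 4-methoxybenzyl chloride, Bu4NI (cat.), 0 °C to rt
Reagents that add atoms: 4-methoxybenzyl chloride, COc1ccc(CCl)cc1
Why: Williamson etherification of the mono-alkoxide; the excess of diol keeps the bis-ether low.

Step 3
Reactants: 6 3-[(4-methoxybenzyl)oxy]propan-1-ol
Product: 7 3-[(4-methoxybenzyl)oxy]propanal
Conditions: TEMPO (2,2,6,6-tetramethylpiperidin-1-oxyl, 10 mol%), PhI(OAc)2, CH2Cl2, rt
Reagents that add atoms: none
Why: Oxoammonium-mediated oxidation of a primary alcohol stops at the aldehyde and is base-free, so the β-alkoxy aldehyde does not eliminate.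

Step 4
Reactants: 4 (R)-4-benzyl-3-(pent-4-enoyl)oxazolidin-2-one; 7 3-[(4-methoxybenzyl)oxy]propanal
Product: 9 (R)-4-benzyl-3-{(2R,3S)-2-allyl-3-hydroxy-5-[(4-methoxybenzyl)oxy]pentanoyl}oxazolidin-2-one, via dibutylboron Z-enolate 8 (not isolated)
Conditions: Bu2BOTf, iPr2NEt, CH2Cl2, 0 °C; then 7, −78 to 0 °C; pH 7 buffer, MeOH, H2O2, 0 °C
Reagents that add atoms: dibutylboron triflate, CCCCB(CCCC)OS(=O)(=O)C(F)(F)F (its Bu2B group is carried only by 8)
Why: Evans syn aldol: the Z boron enolate reacts through a chair Zimmerman–Traxler transition state with the imide dipoles opposed, and the (R)-benzyl group shields one enolate face, which sets C8 (2R of the acyl chain) and C9 (3S) in the syn relationship needed for the cis C7-chain/O9 arrangement.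

Step 5
Reactants: 9 (R)-4-benzyl-3-{(2R,3S)-2-allyl-3-hydroxy-5-[(4-methoxybenzyl)oxy]pentanoyl}oxazolidin-2-one
Product: 10 (R)-4-benzyl-3-{(2R,3S)-2-allyl-3-[(tert-butyldimethylsilyl)oxy]-5-[(4-methoxybenzyl)oxy]pentanoyl}oxazolidin-2-one
Conditions: TBSOTf, 2,6-lutidine, CH2Cl2, −78 to 0 °C
Reagents that add atoms: tert-butyldimethylsilyl triflate, CC(C)(C)[Si](C)(C)OS(=O)(=O)C(F)(F)F
Why: Silylation of the hindered aldol hydroxyl with the reactive triflate; it blocks retro-aldol in the next step and installs the O9 group kept to the end.

Step 6
Reactants: 10 (R)-4-benzyl-3-{(2R,3S)-2-allyl-3-[(tert-butyldimethylsilyl)oxy]-5-[(4-methoxybenzyl)oxy]pentanoyl}oxazolidin-2-one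
Product: 11 (2S,3S)-2-allyl-3-[(tert-butyldimethylsilyl)oxy]-5-[(4-methoxybenzyl)oxy]pentan-1-ol
Conditions: LiBH4, MeOH (1 equiv), THF, 0 °C
Reagents that add atoms: none
Why: Reductive cleavage of the imide at the exocyclic carbonyl gives the C7 alcohol and returns the auxiliary; C8 is not enolised under hydride conditions (the descriptor changes only because of the priority rules).

Step 7
Reactants: 11 (2S,3S)-2-allyl-3-[(tert-butyldimethylsilyl)oxy]-5-[(4-methoxybenzyl)oxy]pentan-1-ol
Product: 12 tert-butyl{[(3S,4R)-4-(iodomethyl)-1-[(4-methoxybenzyl)oxy]hept-6-en-3-yl]oxy}dimethylsilane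
Conditions: I2, PPh3, imidazole, CH2Cl2, 0 °C to rt
Reagents that add atoms: iodine, II
Why: Appel-type iodination (Garegg–Samuelsson conditions): SN2 displacement of the alkoxyphosphonium at the primary C7, with no change at C8 or C9.

Step 8
Reactants: 12 tert-butyl{[(3S,4R)-4-(iodomethyl)-1-[(4-methoxybenzyl)oxy]hept-6-en-3-yl]oxy}dimethylsilane; 13 methyl 6-bromohexanoate
Product: 15 methyl (8R,9S)-8-allyl-9-[(tert-butyldimethylsilyl)oxy]-11-[(4-methoxybenzyl)oxy]undecanoate, via (6-methoxy-6-oxohexyl)zinc bromide 14 (not isolated)
Conditions: 13, Zn dust, I2 (5 mol%), DMA, 70 °C; then 12, Ni(cod)2 (4 mol%), s-Bu-Pybox [2,6-bis(4-sec-butyl-4,5-dihydrooxazol-2-yl)pyridine, 8 mol%], DMA, rt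
Reagents that add atoms: zinc, [Zn] (carried only by 14)
Why: Zinc insertion gives an ester-tolerant alkylzinc, and the nickel/pybox-catalysed alkyl–alkyl Negishi coupling joins C6 to C7; the primary iodide is activated by halogen abstraction rather than by SN2-type oxidative addition, so the β-branch at C8 is tolerated and C8/C9 are not involved.

Step 9
Reactants: 15 methyl (8R,9S)-8-allyl-9-[(tert-butyldimethylsilyl)oxy]-11-[(4-methoxybenzyl)oxy]undecanoate; 16 oct-1-en-3-one
Product: 17 methyl (8R,9S)-9-[(tert-butyldimethylsilyl)oxy]-11-[(4-methoxybenzyl)oxy]-8-[(E)-4-oxonon-2-en-1-yl]undecanoate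
Conditions: 16 (3 equiv), second-generation Hoveyda–Grubbs catalyst (5 mol%), CH2Cl2, 40 °C
Reagents that add atoms: none
Why: Olefin cross-metathesis of a terminal alkene with an electron-poor vinyl ketone that is reluctant to homodimerise, so the cross product should dominate with 16 in excess; the conjugated E alkene is the thermodynamic product.

Step 10
Reactants: 17 methyl (8R,9S)-9-[(tert-butyldimethylsilyl)oxy]-11-[(4-methoxybenzyl)oxy]-8-[(E)-4-oxonon-2-en-1-yl]undecanoate
Product: 18 methyl (8R,9S)-9-[(tert-butyldimethylsilyl)oxy]-11-hydroxy-8-[(E)-4-oxonon-2-en-1-yl]undecanoate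
Conditions: DDQ, CH2Cl2/pH 7 buffer (10:1), 0 °C
Reagents that add atoms: none
Why: Oxidative cleavage of the electron-rich benzyl ether by hydride abstraction and hydrolysis; the silyl ether, ester and enone are inert to DDQ at this temperature.

Step 11
Reactants: 18 methyl (8R,9S)-9-[(tert-butyldimethylsilyl)oxy]-11-hydroxy-8-[(E)-4-oxonon-2-en-1-yl]undecanoate
Product: 19 methyl (8R,9S)-9-[(tert-butyldimethylsilyl)oxy]-11-oxo-8-[(E)-4-oxonon-2-en-1-yl]undecanoate
Conditions: Dess–Martin periodinane, CH2Cl2, 0 °C to rt
Reagents that add atoms: none
Why: Dess–Martin oxidation is neutral to weakly acidic, so the β-silyloxy aldehyde is formed without base and can be used at once.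

Step 12
Reactants: 19 methyl (8R,9S)-9-[(tert-butyldimethylsilyl)oxy]-11-oxo-8-[(E)-4-oxonon-2-en-1-yl]undecanoate
Product: 20 methyl (8R,9S,11R,12R,13E)-9-[(tert-butyldimethylsilyl)oxy]-11-hydroxy-15-oxoprost-13-en-1-oate
Conditions: DBU (1,8-diazabicyclo[5.4.0]undec-7-ene, 0.3 equiv), MeCN (0.01 M), 0 °C to rt; AcOH quench
Reagents that add atoms: none
Why: DBU reversibly removes a C12 proton of 19 to give the extended dienolate (O–C15=C14–C13=C12), whose terminal carbon C12 adds to the C11 aldehyde, and proton transfer to the aldolate returns the conjugated E enone. The closest known reaction type is the base-mediated intramolecular vinylogous aldol addition of a γ-enolisable enone to a tethered aldehyde. The cyclopentane (C8–C9–C10–C11–C12) closes in a 5-exo-trig mode at the carbonyl, enolexo with respect to the dienolate, so the C12=C13 bond of the nucleophile stays outside the ring. C12 is controlled by C8: the enone arm takes the face trans to the C7 chain, and because H12 stays γ-acidic in 20 this centre can also be corrected by reprotonation. C11 is controlled by C12 and C9: the hydroxyl should settle trans to the C12 arm and cis-1,3 (both pseudo-equatorial) to the C9 silyloxy group, the arrangement reached when the aldol addition is reversible. γ-Selectivity is secured by ring size, since attack through C14 would need a seven-membered ring containing the C12=C13 bond and the C16 enolate would need a nine-membered ring. The competing chemistry is that of the C10 enolate of the aldehyde (loss of the C9 silyloxy group, or 5-exo conjugate addition to C13); substoichiometric base, low temperature, high dilution, an early quench and the bulky, poorly leaving silyl ether next to C10 are chosen to hold it back.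

Step 13
Reactants: 20 methyl (8R,9S,11R,12R,13E)-9-[(tert-butyldimethylsilyl)oxy]-11-hydroxy-15-oxoprost-13-en-1-oate
Product: 21 methyl (8R,9S,11R,12R,13E,15S)-9-[(tert-butyldimethylsilyl)oxy]-11,15-dihydroxyprost-13-en-1-oate
Conditions: (R)-2-methyl-CBS-oxazaborolidine [(3aR)-1-methyl-3,3-diphenyltetrahydro-1H,3H-pyrrolo[1,2-c][1,3,2]oxazaborole, 0.3 equiv], catecholborane (3 equiv), toluene, −78 °C; MeOH, then aq. NaHCO3
Reagents that add atoms: none
Why: Corey–Bakshi–Shibata reduction: the ketone binds the catalyst boron with the alkenyl group as the large substituent away from the catalyst, and hydride is delivered to the Re face of C15, giving 15S; catecholborane at low temperature avoids conjugate reduction, and the excess covers the free C11 hydroxyl.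

Step 14
Reactants: 21 methyl (8R,9S,11R,12R,13E,15S)-9-[(tert-butyldimethylsilyl)oxy]-11,15-dihydroxyprost-13-en-1-oate
Product: 23 prostaglandin F1α [(8R,9S,11R,12R,13E,15S)-9,11,15-trihydroxyprost-13-en-1-oic acid], via prostaglandin F1α methyl ester 22 (not isolated)
Conditions: Bu4NF (TBAF), THF, rt; then LiOH, H2O/MeOH, rt; aq. HCl to pH 4, 0 °C
Reagents that add atoms: lithium hydroxide, [Li+].[OH-] (supplies the carboxyl OH oxygen)
Why: Fluoride cleaves the Si–O bond and hydroxide then saponifies the methyl ester by acyl–oxygen cleavage in the same flask; neither reagent affects a stereocentre or the allylic alcohol, and the triol acid has no β-ketol to dehydrate.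

## Compound list

1 | pent-4-enoic acid | C=CCCC(=O)O | starting material
2 | (R)-4-benzyloxazolidin-2-one | O=C1N[C@H](Cc2ccccc2)CO1 | starting material
3 | pent-4-enoic pivalic anhydride | C=CCCC(=O)OC(=O)C(C)(C)C | intermediate
4 | (R)-4-benzyl-3-(pent-4-enoyl)oxazolidin-2-one | C=CCCC(=O)N1[C@H](Cc2ccccc2)COC1=O | intermediate
5 | propane-1,3-diol | OCCCO | starting material
6 | 3-[(4-methoxybenzyl)oxy]propan-1-ol | COc1ccc(COCCCO)cc1 | intermediate
7 | 3-[(4-methoxybenzyl)oxy]propanal | COc1ccc(COCCC=O)cc1 | intermediate
8 | dibutylboron Z-enolate of 4 | C=CC/C=C(\OB(CCCC)CCCC)N1[C@H](Cc2ccccc2)COC1=O | intermediate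
9 | (R)-4-benzyl-3-{(2R,3S)-2-allyl-3-hydroxy-5-[(4-methoxybenzyl)oxy]pentanoyl}oxazolidin-2-one | C=CC[C@@H](C(=O)N1[C@H](Cc2ccccc2)COC1=O)[C@@H](O)CCOCc1ccc(OC)cc1 | intermediate
10 | (R)-4-benzyl-3-{(2R,3S)-2-allyl-3-[(tert-butyldimethylsilyl)oxy]-5-[(4-methoxybenzyl)oxy]pentanoyl}oxazolidin-2-one | C=CC[C@@H](C(=O)N1[C@H](Cc2ccccc2)COC1=O)[C@@H](O[Si](C)(C)C(C)(C)C)CCOCc1ccc(OC)cc1 | intermediate
11 | (2S,3S)-2-allyl-3-[(tert-butyldimethylsilyl)oxy]-5-[(4-methoxybenzyl)oxy]pentan-1-ol | C=CC[C@@H](CO)[C@@H](O[Si](C)(C)C(C)(C)C)CCOCc1ccc(OC)cc1 | intermediate
12 | tert-butyl{[(3S,4R)-4-(iodomethyl)-1-[(4-methoxybenzyl)oxy]hept-6-en-3-yl]oxy}dimethylsilane | C=CC[C@@H](CI)[C@@H](O[Si](C)(C)C(C)(C)C)CCOCc1ccc(OC)cc1 | intermediate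
13 | methyl 6-bromohexanoate | COC(=O)CCCCCBr | starting material
14 | (6-methoxy-6-oxohexyl)zinc bromide | COC(=O)CCCCC[Zn]Br | intermediate
15 | methyl (8R,9S)-8-allyl-9-[(tert-butyldimethylsilyl)oxy]-11-[(4-methoxybenzyl)oxy]undecanoate | C=CC[C@@H](CCCCCCC(=O)OC)[C@@H](O[Si](C)(C)C(C)(C)C)CCOCc1ccc(OC)cc1 | intermediate
16 | oct-1-en-3-one | CCCCCC(=O)C=C | starting material
17 | methyl (8R,9S)-9-[(tert-butyldimethylsilyl)oxy]-11-[(4-methoxybenzyl)oxy]-8-[(E)-4-oxonon-2-en-1-yl]undecanoate | CCCCCC(=O)/C=C/C[C@@H](CCCCCCC(=O)OC)[C@@H](O[Si](C)(C)C(C)(C)C)CCOCc1ccc(OC)cc1 | intermediate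
18 | methyl (8R,9S)-9-[(tert-butyldimethylsilyl)oxy]-11-hydroxy-8-[(E)-4-oxonon-2-en-1-yl]undecanoate | CCCCCC(=O)/C=C/C[C@@H](CCCCCCC(=O)OC)[C@@H](O[Si](C)(C)C(C)(C)C)CCO | intermediate
19 | methyl (8R,9S)-9-[(tert-butyldimethylsilyl)oxy]-11-oxo-8-[(E)-4-oxonon-2-en-1-yl]undecanoate | CCCCCC(=O)/C=C/C[C@@H](CCCCCCC(=O)OC)[C@@H](O[Si](C)(C)C(C)(C)C)CC=O | intermediate
20 | methyl (8R,9S,11R,12R,13E)-9-[(tert-butyldimethylsilyl)oxy]-11-hydroxy-15-oxoprost-13-en-1-oate | CCCCCC(=O)/C=C/[C@@H]1[C@@H](CCCCCCC(=O)OC)[C@@H](O[Si](C)(C)C(C)(C)C)C[C@H]1O | intermediate
21 | methyl (8R,9S,11R,12R,13E,15S)-9-[(tert-butyldimethylsilyl)oxy]-11,15-dihydroxyprost-13-en-1-oate | CCCCC[C@H](O)/C=C/[C@@H]1[C@@H](CCCCCCC(=O)OC)[C@@H](O[Si](C)(C)C(C)(C)C)C[C@H]1O | intermediate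
22 | prostaglandin F1α methyl ester | CCCCC[C@H](O)/C=C/[C@@H]1[C@@H](CCCCCCC(=O)OC)[C@@H](O)C[C@H]1O | intermediate
23 | prostaglandin F1α | CCCCC[C@H](O)/C=C/[C@@H]1[C@@H](CCCCCCC(=O)O)[C@@H](O)C[C@H]1O | target

## Step count and least certain steps

Total: 14 steps. Longest linear sequence: 13 steps (5 to 23 through steps 2–14).

**Step 12 (key step).** The most likely failure is enolisation of the aldehyde towards C10 in competition with γ-deprotonation at C12, because the aldehyde α-protons are at least as acidic as the enone γ-protons. The C10 enolate can lose the C9 silyloxy group or add in a 5-exo conjugate fashion to C13. Both processes are irreversible, whereas the desired aldol addition is reversible, so long equilibration would drain material. A second weakness is incomplete control at C11 if retro-aldol exchange is slow under an amidine base.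

Fallback (the ω-chain is attached after ring closure; it sets out from 15 and comes back at 20):
- Allylic C–H acetoxylation of the terminal alkene of 15 (Pd(OAc)2, benzoquinone, DMSO/AcOH, 40 °C) should give the linear allylic acetate methyl (8R,9S)-8-[(E)-3-acetoxyprop-1-en-1-yl]-9-[(tert-butyldimethylsilyl)oxy]-11-[(4-methoxybenzyl)oxy]undecanoate F1.
- DDQ then frees the primary alcohol, giving methyl (8R,9S)-8-[(E)-3-acetoxyprop-1-en-1-yl]-9-[(tert-butyldimethylsilyl)oxy]-11-hydroxyundecanoate F2.
- Dess–Martin oxidation gives methyl (8R,9S)-8-[(E)-3-acetoxyprop-1-en-1-yl]-9-[(tert-butyldimethylsilyl)oxy]-11-oxoundecanoate F3.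
- Pd(PPh3)4-catalysed ionisation of the acetate in the presence of InI (indium monoiodide; umpolung allylation) turns the C12–C13–C14 allyl unit into an allylindium nucleophile. It adds through C12 to the C11 aldehyde under neutral conditions, closing the same C11–C12 bond and leaving a vinyl group at C12: methyl 7-[(1R,2R,3R,5S)-5-[(tert-butyldimethylsilyl)oxy]-3-hydroxy-2-vinylcyclopentyl]heptanoate F4. A chair-like transition state of the E-allylindium is expected to favour the 11,12-trans isomer; an 11-epimer would be removed at this stage.
- Cross-metathesis of F4 with 16 under the conditions of step 9 gives 20.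

**Step 8.** The most likely failure is slow coupling at the β-branched primary carbon, with β-hydride elimination or reduction of the alkylnickel intermediate; transfer of a hydrogen from C11 to the transient C7 radical is also possible.

Fallback (polarity reversed, copper catalysis; it sets out from 11 and comes back at 15):
- Appel bromination (CBr4, PPh3) gives {[(3S,4R)-4-(bromomethyl)-1-[(4-methoxybenzyl)oxy]hept-6-en-3-yl]oxy}(tert-butyl)dimethylsilane F5.
- Magnesium insertion in THF gives {(2R,3S)-2-allyl-3-[(tert-butyldimethylsilyl)oxy]-5-[(4-methoxybenzyl)oxy]pentyl}magnesium bromide F6, whose γ-silyloxy group cannot be lost by β-elimination.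
- Li2CuCl4-catalysed coupling of F6 with 13 in THF/NMP at 0 °C, where the primary bromide reacts faster than the ester, gives 15.

**Step 9.** The most likely failure is incomplete metathesis with homodimerisation of 15, because the vinyl ketone is a poor partner for the propagating carbene and the catalyst decays on long heating.

Fallback (olefination instead of metathesis; it sets out from 15 and comes back at 17):
- Oxidative cleavage of the terminal alkene (OsO4 cat., NaIO4, 2,6-lutidine, dioxane/H2O) gives methyl (8R,9S)-9-[(tert-butyldimethylsilyl)oxy]-11-[(4-methoxybenzyl)oxy]-8-(2-oxoethyl)undecanoate F7.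
- Horner–Wadsworth–Emmons reaction with dimethyl (2-oxoheptyl)phosphonate (LiCl, iPr2NEt, MeCN) gives the E enone 17.

**Step 13.** The most likely failure is insufficient facial selectivity at C15, because the C11 hydroxyl (as its borate) and the ring substituent at C12 may oppose the catalyst.

Fallback (separation and recycling instead of reagent control; it sets out from 20 and comes back at 21):
- Luche reduction (NaBH4, CeCl3·7H2O, MeOH, −78 °C) gives 21 together with its epimer methyl (8R,9S,11R,12R,13E,15R)-9-[(tert-butyldimethylsilyl)oxy]-11,15-dihydroxyprost-13-en-1-oate F8.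
- The epimers are separated by chromatography. F8 is returned to 20 by selective oxidation of the allylic alcohol with MnO2 and reduced again, so the material converges on 21.

Further compounds
F1 | step 12 | methyl (8R,9S)-8-[(E)-3-acetoxyprop-1-en-1-yl]-9-[(tert-butyldimethylsilyl)oxy]-11-[(4-methoxybenzyl)oxy]undecanoate | CC(=O)OC/C=C/[C@@H](CCCCCCC(=O)OC)[C@@H](O[Si](C)(C)C(C)(C)C)CCOCc1ccc(OC)cc1
F2 | step 12 | methyl (8R,9S)-8-[(E)-3-acetoxyprop-1-en-1-yl]-9-[(tert-butyldimethylsilyl)oxy]-11-hydroxyundecanoate | CC(=O)OC/C=C/[C@@H](CCCCCCC(=O)OC)[C@@H](O[Si](C)(C)C(C)(C)C)CCO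
F3 | step 12 | methyl (8R,9S)-8-[(E)-3-acetoxyprop-1-en-1-yl]-9-[(tert-butyldimethylsilyl)oxy]-11-oxoundecanoate | CC(=O)OC/C=C/[C@@H](CCCCCCC(=O)OC)[C@@H](O[Si](C)(C)C(C)(C)C)CC=O
F4 | step 12 | methyl 7-[(1R,2R,3R,5S)-5-[(tert-butyldimethylsilyl)oxy]-3-hydroxy-2-vinylcyclopentyl]heptanoate | C=C[C@@H]1[C@@H](CCCCCCC(=O)OC)[C@@H](O[Si](C)(C)C(C)(C)C)C[C@H]1O
F5 | step 8 | {[(3S,4R)-4-(bromomethyl)-1-[(4-methoxybenzyl)oxy]hept-6-en-3-yl]oxy}(tert-butyl)dimethylsilane | C=CC[C@@H](CBr)[C@@H](O[Si](C)(C)C(C)(C)C)CCOCc1ccc(OC)cc1
F6 | step 8 | {(2R,3S)-2-allyl-3-[(tert-butyldimethylsilyl)oxy]-5-[(4-methoxybenzyl)oxy]pentyl}magnesium bromide | C=CC[C@@H](C[Mg]Br)[C@@H](O[Si](C)(C)C(C)(C)C)CCOCc1ccc(OC)cc1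
F7 | step 9 | methyl (8R,9S)-9-[(tert-butyldimethylsilyl)oxy]-11-[(4-methoxybenzyl)oxy]-8-(2-oxoethyl)undecanoate | O=CC[C@@H](CCCCCCC(=O)OC)[C@@H](O[Si](C)(C)C(C)(C)C)CCOCc1ccc(OC)cc1
F8 | step 13 | methyl (8R,9S,11R,12R,13E,15R)-9-[(tert-butyldimethylsilyl)oxy]-11,15-dihydroxyprost-13-en-1-oate | CCCCC[C@@H](O)/C=C/[C@@H]1[C@@H](CCCCCCC(=O)OC)[C@@H](O[Si](C)(C)C(C)(C)C)C[C@H]1O
A1 | alternative 1 | succinaldehyde | O=CCCC=O
A2 | alternative 1 | (3aR,6aS)-2-hydroxy-3,3a,6,6a-tetrahydro-2H-cyclopenta[b]furan-5-carbaldehyde (anomers) | O=CC1=C[C@H]2CC(O)O[C@H]2C1
A3 | alternative 2 | dihomo-γ-linolenic acid [(8Z,11Z,14Z)-icosa-8,11,14-trienoic acid] | CCCCC/C=C\C/C=C\C/C=C\CCCCCCC(=O)O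
A4 | alternative 2 | PGG1 (9,11-endoperoxide 15-hydroperoxide) | CCCCC[C@H](OO)/C=C/[C@@H]1[C@@H](CCCCCCC(=O)O)[C@@H]2C[C@H]1OO2
A5 | alternative 3 | 11-methyl 1-(prop-2-en-1-yl) (4R)-4-[1,3-bis(benzyloxy)propan-2-yl]-2-diazo-3-oxoundecanedioate | C=CCOC(=O)C(=[N+]=[N-])C(=O)[C@H](CCCCCCC(=O)OC)C(COCc1ccccc1)COCc1ccccc1
A6 | alternative 3 | prop-2-en-1-yl (3R,4S,5S)-5-(benzyloxy)-4-[(benzyloxy)methyl]-3-(7-methoxy-7-oxoheptyl)-2-oxocyclopentane-1-carboxylate (C1 epimers) | C=CCOC(=O)C1C(=O)[C@H](CCCCCCC(=O)OC)[C@@H](COCc2ccccc2)[C@@H]1OCc3ccccc3
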